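**Retrosynthetic overview**

1. Feature: the target is a bicyclo[3.1.1]heptan-2-one. Its cyclobutane C4–C5–C6–C7 carries the ketone bridge C8(=O)–C9–C10(Me) on the 1,3-pair C5/C7 and the bridge C3(OAng)–C2–C1(OAng)–C11(Me)(CH2OH) on the other 1,3-pair C4/C6. C6 lies diagonal to the quaternary C4, so a 1-methyl-3-oxocyclobutane-1-carboxylate with C6 as its carbonyl carbon already holds the four-membered ring, with C5 and C7 as its two α-carbons.
2. Key disconnection C5–C10 and C7–C8: α,α′-annulation of the C2-symmetric pyrrolidine enamine of the cyclobutanone ester with acryloyl chloride gives the bicyclo[3.1.1]heptane-2,6-dione and sets C4, C5 and C7.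
3. C6=C11 by Peterson olefination, then hydrogenation from the bridge face (C6); C10 methyl by enone formation and cuprate addition.
4. C1–C2 by acylation of a C3 β-hydroxy sulfone dianion closes the seven-membered ring after a CBS reduction (C3); Evans–Tishchenko reduction (C1), hydroxyl-directed C–H silylation and oxidation (C11), then angeloylation.
5. Ring order: cyclobutane (purchased), six-membered ketone ring (step 3), seven-membered ring (step 14).

Key step: step 3

Remark on locants: C1 and C3 are the angeloyloxy carbons with C2 between them; C4 is the methyl-bearing quaternary cyclobutane carbon; C5 and C7 are the cyclobutane CH groups; C6 is the cyclobutane CH bonded to C11; C8 is the ketone carbon (on C7), C9 its CH2, C10 the methyl-bearing CH (on C5); C11 carries methyl and CH2OH. On C4 and C6, "syn" means pointing over the C8–C10 bridge and "anti" means pointing away from it. The target has C4-methyl syn, C3 anti, C6–H syn and C11 anti.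

Assumption: for a reagent attacking C5 or C6, the ester on C4 is taken to be the larger of the two C4 substituents, so that reagents enter anti to it.

**Route**

Step 1
Reactants: 1 1-methyl-3-oxocyclobutane-1-carboxylic acid
Product: 2 benzyl 1-methyl-3-oxocyclobutane-1-carboxylate
Conditions: BnBr, K2CO3, DMF, rt
Reagents that add atoms: benzyl bromide, BrCc1ccccc1
Why: SN2 O-alkylation of the carboxylate leaves the ketone untouched, and the benzyl ester is chosen because it can later be cleaved by hydrogenolysis in the presence of a ketal.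

Step 2
Reactants: 2 benzyl 1-methyl-3-oxocyclobutane-1-carboxylate; 3 (2R,5R)-2,5-dimethylpyrrolidine
Product: 4 benzyl 3-[(2R,5R)-2,5-dimethylpyrrolidin-1-yl]-1-methylcyclobut-2-ene-1-carboxylate (enamine drawn with the C5=C6 double bond)
Conditions: TsOH·H2O (1 mol%), 4 Å molecular sieves, benzene, 60 °C
Reagents that add atoms: none
Why: Acid-catalysed enamine formation with the reactive cyclobutanone should give two double-bond regioisomers that are diastereomers and interconvert through the iminium ion, so no stereocenter is fixed here.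

Step 3
Reactants: 4 enamine of the cyclobutanone ester; 5 acryloyl chloride
Product: 8 benzyl (1R,5R,7R)-7-methyl-2,6-dioxobicyclo[3.1.1]heptane-7-carboxylate, via enamine acid chloride 6 (not isolated), via bicyclic iminium chloride 7 (not isolated)
Conditions: acryloyl chloride (1.05 equiv), MeCN, −20 to 60 °C; then NaOAc, AcOH, H2O, rt
Reagents that add atoms: water, O
Why: Proposed new method: enamine carbon C5 adds to the β-carbon of acryloyl chloride (directly, or by N-acylation and [3,3] shift), the enamine re-forms towards C7 and is C-acylated by the tethered acyl chloride or ketene, and buffered hydrolysis of iminium salt 7 frees the C6 ketone; the closest known reaction type is the α,α′-annulation of cyclohexanone and cyclopentanone enamines with acryloyl chloride to bridged bicyclic diketones. The ring C5–C6–C7–C8–C9–C10 closes by a 6-(enolendo)-exo-trig acylation, and because C5 and C7 are 1,3 on the cyclobutane the only possible product is the one-carbon-bridged bicyclo[3.1.1]heptane. C5 is set by attack on the enamine face anti to the benzyl ester, which in the matched enamine regioisomer is also the face left open by the pyrrolidine methyl group next to C5; C7 follows because the new bridge must be cis on the four-membered ring; C4 becomes stereogenic with its methyl syn to the bridge. The step needs face selectivity (secured by the ester on C4) and a choice between the enantiotopic α-carbons (secured by the C2-symmetric amine, the mismatched regioisomer equilibrating through the iminium ion). The acylation is irreversible, which is what should allow the strained, non-enolisable β-diketone to form, and the hydrolysis is buffered because nucleophiles could open it by retro-Claisen cleavage.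

Step 4
Reactants: 8 bicyclic dione
Product: 9 benzyl 2-(tert-butyldimethylsilyloxy)-7-methyl-6-oxobicyclo[3.1.1]hept-2-ene-7-carboxylate (C8 silyl enol ether)
Conditions: TBSOTf, Et3N, CH2Cl2, −78 to 0 °C
Reagents that add atoms: tert-butyldimethylsilyl trifluoromethanesulfonate, CC(C)(C)[Si](C)(C)OS(=O)(=O)C(F)(F)F
Why: Soft enolisation can only occur at C8 towards C9 because both α-carbons of C6 are bridgeheads, and the enol ether removes the β-dicarbonyl relationship so that a later alkoxide at C6 cannot fragment by retro-aldol cleavage.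

Step 5
Reactants: 9 C8 silyl enol ether; 10 ethyl (trimethylsilyl)acetate
Product: 11 benzyl 2-(tert-butyldimethylsilyloxy)-6-(2-ethoxy-2-oxoethylidene)-7-methylbicyclo[3.1.1]hept-2-ene-7-carboxylate (mixture of alkene isomers)
Conditions: 10, LiN(i-Pr)2, THF, −78 °C; then 9, −78 °C to rt
Reagents that add atoms: none
Why: Peterson olefination, in which the small lithium ester enolate adds to the strained, non-enolisable cyclobutanone and the β-silyl alkoxide eliminates on warming; the face of addition does not matter because C6 becomes trigonal again.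

Step 6
Reactants: 11 C6 alkylidene ester
Product: 12 benzyl 2-(tert-butyldimethylsilyloxy)-6-(2-ethoxy-2-oxoethyl)-7-methylbicyclo[3.1.1]hept-2-ene-7-carboxylate (C6–H syn to the bridge; side chain anti and cis to the ester)
Conditions: H2 (1 atm), Pd/C (10%), Ph2S (1 mol%), EtOAc, rt
Reagents that add atoms: none
Why: Hydrogenation over sulfide-poisoned Pd/C reduces the strained exocyclic alkene while sparing the benzyl ester and the enol ether, and hydrogen should enter C6 from the face turned to the flat C8=C9 bridge because the other face lies under the anti (pseudo-axial) ester on C4; any C6 epimer cannot cyclise in step 14 and would be removed there.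

Step 7
Reactants: 12 saturated diester silyl enol ether
Product: 13 benzyl 6-(2-ethoxy-2-oxoethyl)-7-methyl-2-oxobicyclo[3.1.1]hept-3-ene-7-carboxylate (C9=C10 enone)
Conditions: Pd(OAc)2 (1.1 equiv), MeCN, rt to 40 °C
Reagents that add atoms: none
Why: Saegusa–Ito oxidation, in which the palladium enolate at C9 undergoes β-hydride elimination from C10, its only β-CH position.

Step 8
Reactants: 13 enone
Product: 14 benzyl 6-(2-ethoxy-2-oxoethyl)-4,7-dimethyl-2-oxobicyclo[3.1.1]heptane-7-carboxylate (C10 methyl on the face of the C6 bridge)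
Conditions: Me2CuLi, Et2O, −78 to −30 °C
Reagents that add atoms: lithium dimethylcuprate, [Li+].C[Cu-]C
Why: Cuprate conjugate addition, as with related pinane-type enones, should occur anti to the syn methyl on C4 that covers one face of the enone, which sets C10 as in the target; the hindered esters are inert to the cuprate.

Step 9
Reactants: 14 C10-methyl ketone
Product: 15 C8 ethylene ketal of 14
Conditions: ethylene glycol, TsOH·H2O (cat.), benzene, reflux, Dean–Stark
Reagents that add atoms: ethylene glycol, OCCO
Why: Acid-catalysed ketalisation with removal of water masks the C8 ketone against the carbanions, borane and silane used in steps 10 to 17.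

Step 10
Reactants: 15 ketal diester
Product: 17 ketal diester with C11 gem-dimethyl, via monomethyl ester 16 (not isolated)
Conditions: LiN(i-Pr)2, THF, −78 °C; MeI; then LiN(i-Pr)2, DMPU, −78 °C; MeI, −78 to −20 °C
Reagents that add atoms: iodomethane, CI
Why: Two successive ester enolate alkylations make C11 quaternary with two identical methyl groups, so no stereocenter arises; the benzyl ester has no α-hydrogen, and the low temperature keeps the C11 enolate from attacking it.

Step 11
Reactants: 17 benzyl ethyl diester
Product: 18 C3 carboxylic acid (ethyl ester and ketal retained)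
Conditions: H2 (1 atm), Pd/C (10%), EtOAc, rt
Reagents that add atoms: none
Why: Neutral hydrogenolysis of the benzyl ester leaves the ketal and the ethyl ester untouched.

Step 12
Reactants: 18 C3 carboxylic acid; 19 methyl phenyl sulfone
Product: 21 C3 β-keto sulfone, via acyl imidazolide 20 (not isolated)
Conditions: CDI, THF, 50 °C; then LiCH2SO2Ph (from 19 and n-BuLi, 3.2 equiv), THF, −78 to 0 °C
Reagents that add atoms: none
Why: C-acylation of the sulfonyl carbanion occurs only at the acyl imidazolide, which is far more electrophilic than the hindered α,α-dimethyl ethyl ester, and the excess carbanion deprotonates the acidic product.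

Step 13
Reactants: 21 β-keto sulfone
Product: 22 C3 β-hydroxy sulfone (C3 with the spatial arrangement of the target; S by CIP because of the sulfonyl group)
Conditions: (S)-2-methyl-CBS-oxazaborolidine (20 mol%), BH3·SMe2, THF, −20 °C; then MeOH
Reagents that add atoms: none
Why: Corey–Bakshi–Shibata reduction with the quaternary C4 side as the large and CH2SO2Ph as the small substituent should give the C3 configuration of the target (same sense as acetophenone to (R)-1-phenylethanol); reagent control is used because the two faces of the later seven-membered ring are nearly mirror images.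

Step 14
Reactants: 22 β-hydroxy sulfone
Product: 23 tricyclic β-keto sulfone (C3–OH, C2–SO2Ph as epimer mixture, C1 ketone)
Conditions: LiN(i-Pr)2 (3.3 equiv), THF, −78 to 0 °C, substrate added to the base
Reagents that add atoms: none
Why: Intramolecular Claisen-type acylation (7-exo-trig) of the α-sulfonyl carbanion of the O,C-dianion on the ethyl ester held cis to it on the cyclobutane closes the seven-membered ring, driven by deprotonation of the product; inverse addition forms the dianion before the C3 alkoxide can lactonise.

Step 15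
Reactants: 23 tricyclic β-keto sulfone
Product: 24 tricyclic β-hydroxy ketone (C3–OH, C1 ketone)
Conditions: SmI2 (2.5 equiv), THF–MeOH, −78 °C
Reagents that add atoms: none
Why: Reductive desulfonylation of the α-sulfonyl ketone by single-electron transfer, with the samarium enolate protonated by methanol at low temperature before the C3 hydroxyl can eliminate.

Step 16
Reactants: 24 β-hydroxy ketone
Product: 25 C3 benzoate with free C1–OH (1,3-anti)
Conditions: PhCHO (6 equiv), SmI2 (30 mol%), THF, −10 °C
Reagents that add atoms: benzaldehyde, O=Cc1ccccc1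
Why: Evans–Tishchenko reduction, in which the samarium-bound hemiacetal of the C3 hydroxyl delivers hydride to C1 on the face of the C3 oxygen, should give the anti diol with C3–O benzoylated and the new C1–OH free.

Step 17
Reactants: 25 C3 benzoate C1 alcohol
Product: 27 oxasilolane C1–O–SiEt2–CH2–C11, via diethylsilyl ether 26 (not isolated)
Conditions: Et2SiH2, [Ir(cod)OMe]2 (0.5 mol%), THF, rt; evaporation; then [Ir(cod)OMe]2 (2 mol%), 3,4,7,8-tetramethyl-1,10-phenanthroline (5 mol%), norbornene, THF, 100 °C
Reagents that add atoms: diethylsilane, CC[SiH2]CC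
Why: Iridium-catalysed dehydrogenative O-silylation followed by hydroxyl-directed γ-C–H silylation should close a five-membered oxasilolane at a primary C–H of a C11 methyl; the methyl trans to the C1 oxygen is expected to react, since it is pseudo-equatorial and gauche to oxygen in the conformer with a pseudo-equatorial silyloxy group (the known preference in 2,2-dimethylcycloalkanols), and this sets C11, while the benzoate blocks silylation of the C4 methyl from C3–O and the ketal prevents hydrosilylation at C8.

Step 18
Reactants: 27 oxasilolane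
Product: 28 C1–OH and C11–CH2OH diol with C3 benzoate
Conditions: H2O2 (30% aq.), KHCO3, THF–MeOH, 50 °C
Reagents that add atoms: hydrogen peroxide, OO
Why: Tamao–Fleming oxidation converts the C–Si bond into C–OH and releases C1–OH without touching a stereocenter.

Step 19
Reactants: 28 diol benzoate
Product: 29 primary tert-butyldimethylsilyl ether of 28
Conditions: TBSCl, imidazole, CH2Cl2, 0 °C
Reagents that add atoms: tert-butyldimethylsilyl chloride, CC(C)(C)[Si](C)(C)Cl
Why: Silylation is selective for the primary hydroxyl over the hindered neopentyl secondary C1–OH.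

Step 20
Reactants: 29 silyl ether benzoate
Product: 30 C1,C3-diol with primary silyl ether and C8 ketal
Conditions: NaOMe, MeOH, 45 °C
Reagents that add atoms: none
Why: Methanolysis (transesterification) removes the benzoate, while the silyl ether and the ketal are stable to methoxide.

Step 21
Reactants: 30 C1,C3-diol; 31 angelic acid
Product: 32 C1,C3-bis-angelate with primary silyl ether and C8 ketal
Conditions: 31 (6 equiv), 2,4,6-trichlorobenzoyl chloride (6 equiv), Et3N, toluene, rt; then 30, 80 °C
Reagents that add atoms: none
Why: Yamaguchi esterification through the mixed anhydride, run without a nucleophilic catalyst, is the established way to acylate hindered secondary alcohols with angelic acid without Z-to-E isomerisation to the tiglate.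

Step 22
Reactants: 32 protected bis-angelate
Product: 33 CNP0287707.1
Conditions: HCl (1 M aq.), THF, 0 °C to rt
Reagents that add atoms: water, O
Why: Dilute aqueous acid hydrolyses the ketal and the primary silyl ether, while the angelates of hindered secondary alcohols survive and the low temperature limits acyl shift from C1–O to the primary hydroxyl.

**Compound list**

1 | 1-methyl-3-oxocyclobutane-1-carboxylic acid | CC1(CC(=O)C1)C(=O)O | starting material
2 | benzyl 1-methyl-3-oxocyclobutane-1-carboxylate | O=C(OCc1ccccc1)C1(C)CC(=O)C1 | intermediate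
3 | (2R,5R)-2,5-dimethylpyrrolidine | C[C@@H]1CC[C@@H](C)N1 | starting material
4 | benzyl 3-[(2R,5R)-2,5-dimethylpyrrolidin-1-yl]-1-methylcyclobut-2-ene-1-carboxylate (enamine, C5=C6 regioisomer) | O=C(OCc1ccccc1)[C@]1(C)C=C(N2[C@H](C)CC[C@H]2C)C1 | intermediate
5 | acryloyl chloride | C=CC(=O)Cl | starting material
6 | enamine acid chloride (C5 carries CH2CH2COCl, enamine towards C7) | O=C(OCc1ccccc1)[C@]1(C)[C@@H](CCC(=O)Cl)C(N2[C@H](C)CC[C@H]2C)=C1 | intermediate
7 | bicyclic iminium chloride (C6=N+ of the dione) | O=C(OCc1ccccc1)[C@]1(C)[C@@H]2C(=[N+]3[C@H](C)CC[C@H]3C)[C@H]1C(=O)CC2.[Cl-] | intermediate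
8 | benzyl (1R,5R,7R)-7-methyl-2,6-dioxobicyclo[3.1.1]heptane-7-carboxylate (methyl syn to the C8–C10 bridge) | O=C(OCc1ccccc1)[C@]1(C)[C@@H]2C(=O)[C@H]1C(=O)CC2 | intermediate
9 | C8 tert-butyldimethylsilyl enol ether of 8 | O=C(OCc1ccccc1)[C@]1(C)[C@@H]2C(=O)[C@H]1C(O[Si](C)(C)C(C)(C)C)=CC2 | intermediate
10 | ethyl (trimethylsilyl)acetate | CCOC(=O)C[Si](C)(C)C | starting material
11 | C6 (ethoxycarbonyl)methylidene derivative of 9 | O=C(OCc1ccccc1)[C@]1(C)[C@@H]2C([C@H]1C(O[Si](C)(C)C(C)(C)C)=CC2)=CC(=O)OCC | intermediate
12 | C6–H (syn), C6–CH2CO2Et (anti) silyl enol ether | O=C(OCc1ccccc1)[C@]1(C)[C@@H]2[C@@H]([C@H]1C(O[Si](C)(C)C(C)(C)C)=CC2)CC(=O)OCC | intermediate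
13 | C8 ketone, C9=C10 enone | O=C(OCc1ccccc1)[C@]1(C)[C@@H]2[C@@H]([C@H]1C(=O)C=C2)CC(=O)OCC | intermediate
14 | C10-methyl ketone (methyl on the face of the C6 bridge) | O=C(OCc1ccccc1)[C@]1(C)[C@@H]2[C@@H]([C@H]1C(=O)C[C@H]2C)CC(=O)OCC | intermediate
15 | C8 ethylene ketal of 14 | O=C(OCc1ccccc1)[C@]1(C)[C@@H]2[C@@H]([C@H]1C3(OCCO3)C[C@H]2C)CC(=O)OCC | intermediate
16 | C11 monomethyl ester (C11 epimers) | O=C(OCc1ccccc1)[C@]1(C)[C@@H]2[C@@H]([C@H]1C3(OCCO3)C[C@H]2C)C(C)C(=O)OCC | intermediate
17 | C11 gem-dimethyl benzyl ethyl diester | O=C(OCc1ccccc1)[C@]1(C)[C@@H]2[C@@H]([C@H]1C3(OCCO3)C[C@H]2C)C(C)(C)C(=O)OCC | intermediate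
18 | C3 carboxylic acid | OC(=O)[C@]1(C)[C@@H]2[C@@H]([C@H]1C3(OCCO3)C[C@H]2C)C(C)(C)C(=O)OCC | intermediate
19 | methyl phenyl sulfone | CS(=O)(=O)c1ccccc1 | starting material
20 | acyl imidazolide of 18 | O=C(n1ccnc1)[C@]1(C)[C@@H]2[C@@H]([C@H]1C3(OCCO3)C[C@H]2C)C(C)(C)C(=O)OCC | intermediate
21 | C3 β-keto sulfone | O=C(CS(=O)(=O)c1ccccc1)[C@]1(C)[C@@H]2[C@@H]([C@H]1C3(OCCO3)C[C@H]2C)C(C)(C)C(=O)OCC | intermediate
22 | C3 β-hydroxy sulfone (C3 as in the target) | O=S(=O)(c1ccccc1)C[C@@H](O)[C@]1(C)[C@@H]2[C@@H]([C@H]1C3(OCCO3)C[C@H]2C)C(C)(C)C(=O)OCC | intermediate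
23 | tricyclic β-keto sulfone (C3–OH, C2–SO2Ph, C1=O) | O=C1C(S(=O)(=O)c2ccccc2)[C@@H](O)[C@]2(C)[C@@H]3[C@@H]([C@H]2C4(OCCO4)C[C@H]3C)C1(C)C | intermediate
24 | tricyclic β-hydroxy ketone (C3–OH, C1=O) | O=C1C[C@@H](O)[C@]2(C)[C@@H]3[C@@H]([C@H]2C4(OCCO4)C[C@H]3C)C1(C)C | intermediate
25 | C3 benzoate, C1–OH (anti) | O[C@@H]1C[C@@H](OC(=O)c2ccccc2)[C@]2(C)[C@@H]3[C@@H]([C@H]2C4(OCCO4)C[C@H]3C)C1(C)C | intermediate
26 | C1 O-diethylsilyl (Si–H) ether of 25 | CC[SiH](CC)O[C@@H]1C[C@@H](OC(=O)c2ccccc2)[C@]2(C)[C@@H]3[C@@H]([C@H]2C4(OCCO4)C[C@H]3C)C1(C)C | intermediate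
27 | oxasilolane C1–O–SiEt2–CH2–C11 (CH2 trans to C1–O) | CC[Si]1(CC)O[C@@H]2C[C@@H](OC(=O)c3ccccc3)[C@]3(C)[C@@H]4[C@@H]([C@H]3C5(OCCO5)C[C@H]4C)[C@@]2(C)C1 | intermediate
28 | C1–OH, C11–CH2OH, C3 benzoate | O[C@@H]1C[C@@H](OC(=O)c2ccccc2)[C@]2(C)[C@@H]3[C@@H]([C@H]2C4(OCCO4)C[C@H]3C)[C@@]1(C)CO | intermediate
29 | primary TBS ether of 28 | O[C@@H]1C[C@@H](OC(=O)c2ccccc2)[C@]2(C)[C@@H]3[C@@H]([C@H]2C4(OCCO4)C[C@H]3C)[C@@]1(C)CO[Si](C)(C)C(C)(C)C | intermediate
30 | C1,C3-diol, primary TBS ether, C8 ketal | O[C@@H]1C[C@@H](O)[C@]2(C)[C@@H]3[C@@H]([C@H]2C4(OCCO4)C[C@H]3C)[C@@]1(C)CO[Si](C)(C)C(C)(C)C | intermediate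
31 | angelic acid, (Z)-2-methylbut-2-enoic acid | C/C=C(/C)C(=O)O | starting material
32 | C1,C3-bis-angelate, primary TBS ether, C8 ketal | C/C=C(/C)C(=O)O[C@@H]1C[C@@H](OC(=O)/C(C)=C\C)[C@]2(C)[C@@H]3[C@@H]([C@H]2C4(OCCO4)C[C@H]3C)[C@@]1(C)CO[Si](C)(C)C(C)(C)C | intermediate
33 | CNP0287707.1 | C/C=C(/C)C(=O)O[C@@H]1C[C@@H](OC(=O)/C(C)=C\C)[C@]2(C)[C@@H]3[C@@H]([C@H]2C(=O)C[C@H]3C)[C@@]1(C)CO | target

**Step count and risk**

Total step count: 22. Longest linear sequence: 22 steps (from 1).

Most likely to fail:

1. Step 3 (bridging annulation). What may go wrong: N-acylation or polymerisation of acryloyl chloride instead of C-alkylation; failure of the second C–C bond because of the strain of the bridged cyclobutanone; attack syn to the ester (giving the C4-epimeric bicycle, a separable diastereomer); retro-Claisen opening of the dione during hydrolysis. Fallback with known reactions, making the two bonds one at a time: from enamine 4, a Stork enamine Michael addition to tert-butyl acrylate (MeCN, reflux; then aq. AcOH) should give benzyl 2-(3-tert-butoxy-3-oxopropyl)-1-methyl-3-oxocyclobutane-1-carboxylate F1 with the same face and α-carbon selection. TFA in CH2Cl2 then frees the keto acid F2, the benzyl ester being stable. 1H-Benzotriazole and SOCl2 convert it into the N-acylbenzotriazole F3. Soft enolisation (MgBr2·OEt2, i-Pr2NEt, CH2Cl2) acylates C7, the only α-carbon from which a six-membered ring can form, and the route is rejoined at dione 8.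

2. Step 17 (directed C–H silylation). What may go wrong: silylation of the methyl cis to the C1 oxygen (wrong C11 configuration) if the ring reacts through the conformer with a pseudo-axial silyloxy group, or no C–H activation next to the congested quaternary centre. Fallback with a trigonal directing group, setting out from 24: MeONH2·HCl in pyridine gives the O-methyl oxime F4. Oxime-directed acetoxylation (Pd(OAc)2 cat., PhI(OAc)2, AcOH/Ac2O, 80 °C) functionalises the C11 methyl nearest the C=N plane and acetylates C3–OH, giving diacetate F5. K2CO3 in MeOH gives oxime diol F6. Buffered TiCl3 (NH4OAc, aq. THF) cleaves the oxime to dihydroxy ketone F7. Evans–Saksena reduction (Me4NBH(OAc)3, MeCN/AcOH, −30 °C) is directed by the C3–OH and the CH2OH, which sit on the same ring face, and gives triol F8 with C1–OH anti to C3–OH. TBSCl and imidazole then silylate the primary hydroxyl, and the route is rejoined at 30.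

3. Step 6 (hydrogenation of the C6 alkylidene). What may go wrong: poor facial selectivity on the catalyst surface or addition from the ester side (side chain syn, which cannot cyclise later), or hydrogenolysis of the benzyl ester.

**Further compounds**

F1 | step 3 | benzyl 2-(3-tert-butoxy-3-oxopropyl)-1-methyl-3-oxocyclobutane-1-carboxylate | O=C(OCc1ccccc1)[C@]1(C)[C@@H](CCC(=O)OC(C)(C)C)C(=O)C1
F2 | step 3 | 3-[2-(benzyloxycarbonyl)-2-methyl-4-oxocyclobutyl]propanoic acid | O=C(OCc1ccccc1)[C@]1(C)[C@@H](CCC(=O)O)C(=O)C1
F3 | step 3 | N-acylbenzotriazole of F2 | O=C(OCc1ccccc1)[C@]1(C)[C@@H](CCC(=O)n2nnc3ccccc32)C(=O)C1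
F4 | step 17 | C1 O-methyl oxime of 24 | CON=C1C[C@@H](O)[C@]2(C)[C@@H]3[C@@H]([C@H]2C4(OCCO4)C[C@H]3C)C1(C)C
F5 | step 17 | C1 O-methyl oxime, C3 acetate, C11–CH2OAc | CON=C1C[C@@H](OC(C)=O)[C@]2(C)[C@@H]3[C@@H]([C@H]2C4(OCCO4)C[C@H]3C)[C@@]1(C)COC(C)=O
F6 | step 17 | C1 O-methyl oxime, C3–OH, C11–CH2OH | CON=C1C[C@@H](O)[C@]2(C)[C@@H]3[C@@H]([C@H]2C4(OCCO4)C[C@H]3C)[C@@]1(C)CO
F7 | step 17 | C1 ketone, C3–OH, C11–CH2OH | O=C1C[C@@H](O)[C@]2(C)[C@@H]3[C@@H]([C@H]2C4(OCCO4)C[C@H]3C)[C@@]1(C)CO
F8 | step 17 | C1,C3-diol with C11–CH2OH (triol, C8 ketal) | O[C@@H]1C[C@@H](O)[C@]2(C)[C@@H]3[C@@H]([C@H]2C4(OCCO4)C[C@H]3C)[C@@]1(C)CO
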